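**Retrosynthetic overview**

1. The two tropolones are unmasked last from their methyl ethers. Before that, both dihydropyran rings are closed together, O1–C9a and O1'–C9a', by addition–elimination of the C2 and C2' alkoxides on methoxytropone rings.
2. C4–C4a and C4'–C4a' come from a two-fold Negishi coupling of a C10 1,10-diiodide with two equivalents of 5-bromo-2,6-dimethoxy-4-methyltropone. The seven-membered rings are made first, from 2-methylanisole by Birch reduction, dibromocarbene addition and oxidative ring expansion.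
3. The strategy rests on this feature: C2 and C2' are ether carbons allylic to the E,E-buta-1,3-diene linker and C3 carries the methyl. C2–C3 and C2'–C3' are therefore the new bonds of two Ireland–Claisen shifts of the propanoate/acetate of a C2-symmetric (3S,4S)-1,6-bis(4-methoxybenzyloxy)hexa-1,5-diene-3,4-diol; the shifts also create the diene and close no ring.
4. That mixed diester comes from L-tartrate acetonide by double alkyne homologation, mono-propanoylation, acetylation, hydroboration and copper-mediated alkenyl–oxygen coupling with 4-methoxybenzyl alcohol.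

Key step: step 7

Assumption: O-methylation of the bromotropolone is taken to occur mainly at the oxygen that leaves the ring carbonyl β to the ring methoxy group (the push–pull stabilised arrangement). Methylation at the other oxygen would be separated by chromatography.

**Route**

Step 1
Reactants: 1 dimethyl (4R,5R)-2,2-dimethyl-1,3-dioxolane-4,5-dicarboxylate (dimethyl 2,3-O-isopropylidene-L-tartrate)
Product: 3 (4S,5S)-4,5-diethynyl-2,2-dimethyl-1,3-dioxolane, via dialdehyde 2 (not isolated)
Conditions: iBu2AlH, CH2Cl2, −78 °C; then MeOH, K2CO3, dimethyl (1-diazo-2-oxopropyl)phosphonate (2.4 equiv), −78 °C → rt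
Reagents that add atoms: dimethyl (1-diazo-2-oxopropyl)phosphonate, CC(=O)C(=[N+]=[N-])P(=O)(OC)OC
Why: Partial reduction stops at the aluminium hemiacetals, methanol releases the dialdehyde, and Seyferth–Gilbert homologation (Ohira–Bestmann variant) converts each CHO into C≡CH; the trans-acetonide holds the two stereocentres, which are not touched.

Step 2
Reactants: 3 (4S,5S)-4,5-diethynyl-2,2-dimethyl-1,3-dioxolane
Product: 4 (3S,4S)-hexa-1,5-diyne-3,4-diol
Conditions: 2 M aq. HCl, THF, 50 °C
Reagents that add atoms: none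
Why: Acid-catalysed acetal hydrolysis frees the C2-symmetric diol without breaking a bond at either stereocentre.

Step 3
Reactants: 4 (3S,4S)-hexa-1,5-diyne-3,4-diol
Product: 6 (3S,4S)-4-hydroxyhexa-1,5-diyn-3-yl propanoate, via cyclic orthoester 5 (not isolated)
Conditions: EtC(OEt)3, PPTS (cat.), CH2Cl2, rt; then AcOH/H2O, rt
Reagents that add atoms: triethyl orthopropanoate, CCC(OCC)(OCC)OCC; water, O
Why: The 1,2-diol forms a five-membered cyclic orthoester, and mild aqueous acid opens the derived dioxolanylium ion to the mono-ester only (orthoester mono-acylation); since the diol is C2-symmetric, either oxygen gives the same compound and acyl migration is degenerate.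

Step 4
Reactants: 6 (3S,4S)-4-hydroxyhexa-1,5-diyn-3-yl propanoate
Product: 7 (3S,4S)-hexa-1,5-diyne-3,4-diyl acetate propanoate
Conditions: Ac2O, pyridine, DMAP (cat.), CH2Cl2, 0 °C
Reagents that add atoms: acetic anhydride, CC(=O)OC(C)=O
Why: DMAP-catalysed acylation of the remaining secondary propargylic alcohol gives the mixed diester without affecting a stereocentre.

Step 5
Reactants: 7 (3S,4S)-hexa-1,5-diyne-3,4-diyl acetate propanoate
Product: 8 (1E,3S,4S,5E)-1,6-bis(4,4,5,5-tetramethyl-1,3,2-dioxaborolan-2-yl)hexa-1,5-diene-3,4-diyl acetate propanoate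
Conditions: HBpin (2.5 equiv), Cy2BH (cat.), THF, rt
Reagents that add atoms: pinacolborane, B1OC(C)(C)C(C)(C)O1
Why: Borane-catalysed hydroboration: dicyclohexylborane adds syn and anti-Markovnikov to each terminal alkyne and passes the alkenyl group on to pinacolborane, so both boronates should form with E geometry while the esters are left alone by the hindered borane.

Step 6
Reactants: 8 (1E,3S,4S,5E)-1,6-bis(4,4,5,5-tetramethyl-1,3,2-dioxaborolan-2-yl)hexa-1,5-diene-3,4-diyl acetate propanoate; 9 (4-methoxyphenyl)methanol (two equivalents enter the product)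
Product: 10 (1E,3S,4S,5E)-1,6-bis[(4-methoxybenzyl)oxy]hexa-1,5-diene-3,4-diyl acetate propanoate
Conditions: Cu(OAc)2, Et3N, 9 (excess), CH2Cl2, 4 Å MS, air, rt
Reagents that add atoms: (4-methoxyphenyl)methanol (second equivalent of 9), COc1ccc(CO)cc1
Why: Chan–Lam-type oxidative coupling: each alkenyl group passes from boron to copper with retention and the C–O bond forms from a trivalent copper alkenyl alkoxide, giving the E-enol ethers under amine-buffered room-temperature conditions that spare the allylic esters and the acid-labile product; one molecule of 9 is taken up at each alkenyl boronate.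

Step 7
Reactants: 10 (1E,3S,4S,5E)-1,6-bis[(4-methoxybenzyl)oxy]hexa-1,5-diene-3,4-diyl acetate propanoate
Product: 13 (2S,3S,4E,6E,8R)-3,8-bis[(4-methoxybenzyl)oxy]-2-methyldeca-4,6-dienedioic acid, via bis(silyl ketene acetal) 11 (not isolated), via bis(trimethylsilyl) ester 12 (not isolated)
Conditions: LiN(iPr)2, Me3SiCl/Et3N, THF, −78 °C → rt; then aq. NaOH; citric acid to pH 4
Reagents that add atoms: none
Why: LiN(iPr)2 in THF with Me3SiCl already present deprotonates both esters kinetically and traps them at once as bis(silyl ketene acetal) 11 (which also suppresses acyl transfer between the neighbouring esters), the propanoate-derived unit having its methyl cis to the allylic oxygen (E-silyl ketene acetal); on warming, each unit undergoes a concerted [3,3]-sigmatropic Ireland–Claisen shift through a chair, forming C2–C3 and C2'–C3' and moving both double bonds inward to the E,E-diene, and no ring is closed. The closest known reaction type is the ester enolate Claisen rearrangement of glycal esters, in which the bond-forming terminus is likewise an enol ether carbon, together with two-directional versions on bis(allylic) esters. Each tartrate-derived carbinol carbon sits in the chair with its large substituent equatorial, so its C–O configuration is relayed suprafacially to the new C–O centres C2 and C2' and both new alkenes form E. C3 is fixed by the pairing of the E-enol ether (oxygen equatorial at the terminus) with the E-ketene acetal (methyl pseudo-axial), which gives the 2,3-anti relationship, the later trans ring substituents. The step needs regioselectivity in the second shift, because the remaining ketene acetal is then also allylic to the newly formed alkene; the donor oxygen on its own terminus (rate acceleration by a 6-alkoxy group) and the smaller substituent there should steer it to the enol ether carbon.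

Step 8
Reactants: 13 (2S,3S,4E,6E,8R)-3,8-bis[(4-methoxybenzyl)oxy]-2-methyldeca-4,6-dienedioic acid
Product: 14 (2R,3S,4E,6E,8R)-3,8-bis[(4-methoxybenzyl)oxy]-2-methyldeca-4,6-diene-1,10-diol
Conditions: LiAlH4, THF, 0 °C → rt
Reagents that add atoms: none
Why: Hydride reduction of both carboxylic acids (as carboxylates, which do not enolise here) gives the primary alcohols and leaves the ethers, the diene and the three stereocentres unchanged.

Step 9
Reactants: 14 (2R,3S,4E,6E,8R)-3,8-bis[(4-methoxybenzyl)oxy]-2-methyldeca-4,6-diene-1,10-diol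
Product: 15 (2S,3S,4E,6E,8R)-1,10-diiodo-3,8-bis[(4-methoxybenzyl)oxy]-2-methyldeca-4,6-diene
Conditions: I2, PPh3, imidazole, CH2Cl2, 0 °C → rt
Reagents that add atoms: iodine, II
Why: Appel iodination: the primary alcohols are activated as alkoxyphosphonium ions and displaced by iodide at CH2, the secondary ethers being inert.

Step 10
Reactants: 16 2-methylanisole
Product: 17 1-methoxy-2-methylcyclohexa-1,4-diene
Conditions: Li, NH3(l), THF, tBuOH, −78 °C
Reagents that add atoms: none
Why: Birch reduction protonates the two ring positions flanking the donor-substituted carbons, so methoxy and methyl stay together on one tetrasubstituted enol ether double bond of the 1,4-diene.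

Step 11
Reactants: 17 1-methoxy-2-methylcyclohexa-1,4-diene
Product: 18 rac-7,7-dibromo-1-methoxy-6-methylbicyclo[4.1.0]hept-3-ene
Conditions: CHBr3, KOtBu, pentane, −15 → 0 °C
Reagents that add atoms: bromoform, BrC(Br)Br
Why: Electrophilic dibromocarbene (α-elimination of bromoform) adds to the electron-rich tetrasubstituted enol ether double bond in preference to the disubstituted alkene, giving the cis-fused cyclopropane, whose stereocentres are lost again in step 13.

Step 12
Reactants: 18 rac-7,7-dibromo-1-methoxy-6-methylbicyclo[4.1.0]hept-3-ene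
Product: 19 rac-7,7-dibromo-1-methoxy-6-methylbicyclo[4.1.0]heptane-3,4-diol (cis-diol)
Conditions: OsO4 (cat.), N-methylmorpholine N-oxide, acetone/H2O, rt
Reagents that add atoms: N-methylmorpholine N-oxide, C[N+]1([O-])CCOCC1; water, O
Why: Upjohn dihydroxylation of the remaining cis-alkene gives the cis-diol, whose configuration does not matter because both carbinols are oxidised next.

Step 13
Reactants: 19 rac-7,7-dibromo-1-methoxy-6-methylbicyclo[4.1.0]heptane-3,4-diol
Product: 21 5-bromo-2-hydroxy-4-methoxy-6-methylcyclohepta-2,4,6-trien-1-one, via dione 20 (not isolated)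
Conditions: (CF3CO)2O, DMSO, CH2Cl2, −78 °C; then Et3N, −78 °C → rt
Reagents that add atoms: none
Why: Swern-type oxidation gives the 1,2-dione, whose enediol tautomer is a norcaradiene that opens by 6π electrocyclic ring opening to a 7,7-dibromocycloheptatriene and then loses HBr through the bromotropylium ion, leaving methoxy, bromine and methyl on three adjacent carbons of the tropolone.

Step 14
Reactants: 21 5-bromo-2-hydroxy-4-methoxy-6-methylcyclohepta-2,4,6-trien-1-one
Product: 22 5-bromo-2,6-dimethoxy-4-methylcyclohepta-2,4,6-trien-1-one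
Conditions: MeI, K2CO3, acetone, 50 °C
Reagents that add atoms: iodomethane, CI
Why: Williamson O-alkylation of the tropolonate should favour the oxygen remote from the ring methoxy, because the resulting carbonyl is then β to that methoxy (vinylogous ester stabilisation), which is also the arrangement wanted for step 17.

Step 15
Reactants: 15 (2S,3S,4E,6E,8R)-1,10-diiodo-3,8-bis[(4-methoxybenzyl)oxy]-2-methyldeca-4,6-diene; 22 5-bromo-2,6-dimethoxy-4-methylcyclohepta-2,4,6-trien-1-one (two equivalents)
Product: 24 5,5'-[(2R,3R,4E,6E,8R)-3,8-bis[(4-methoxybenzyl)oxy]-2-methyldeca-4,6-diene-1,10-diyl]bis(2,6-dimethoxy-4-methylcyclohepta-2,4,6-trien-1-one), via bis(alkylzinc iodide) 23 (not isolated)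
Conditions: Zn dust, LiCl, THF, 40 °C; then 22 (2.2 equiv), Pd(OAc)2 (cat.), SPhos, THF/NMP, 50 °C
Reagents that add atoms: 5-bromo-2,6-dimethoxy-4-methylcyclohepta-2,4,6-trien-1-one (second equivalent of 22), COc1cc(C)c(Br)c(OC)cc1=O
Why: Zinc inserts into both primary C–I bonds, and a two-fold Negishi coupling (oxidative addition of the tropone C–Br bond to zerovalent palladium, transmetallation, reductive elimination aided by the bulky biarylphosphine) joins one molecule of 22 to each chain end, forming C4–C4a and C4'–C4a'; the γ-alkoxy alkylzincs cannot β-eliminate and halotropolone ethers are competent coupling partners.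

Step 16
Reactants: 24 bis(tropone) bis(4-methoxybenzyl) ether
Product: 25 5,5'-[(2R,3R,4E,6E,8R)-3,8-dihydroxy-2-methyldeca-4,6-diene-1,10-diyl]bis(2,6-dimethoxy-4-methylcyclohepta-2,4,6-trien-1-one)
Conditions: DDQ, CH2Cl2/pH 7 buffer, 0 °C
Reagents that add atoms: none
Why: Oxidative cleavage of the 4-methoxybenzyl ethers: DDQ abstracts hydride from the electron-rich benzylic CH2 and water hydrolyses the oxocarbenium ion, while buffering, low temperature and a small excess should keep the dienylic alcohols and the diene from further oxidation.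

Step 17
Reactants: 25 bis(tropone) diol
Product: 26 (2R,3R)-7-methoxy-2-[(1E,3E)-4-[(2R)-7-methoxy-5-methyl-8-oxo-2,3,4,8-tetrahydrocyclohepta[b]pyran-2-yl]buta-1,3-dien-1-yl]-3,5-dimethyl-3,4-dihydrocyclohepta[b]pyran-8(2H)-one
Conditions: NaH, THF, 0 °C → rt
Reagents that add atoms: none
Why: Each alkoxide adds intramolecularly (6-exo-trig) to C9a, the β-carbon of the methoxy-enone part of its tropone, and methoxide is expelled (addition–elimination at a vinylogous ester), closing both dihydropyran rings with the O–C2 and O–C2' bonds untouched so that all three stereocentres are retained.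

Step 18
Reactants: 26 bis(7-methoxy) ether of the target
Product: 27 (2R,3R)-8-hydroxy-2-[(1E,3E)-4-[(2R)-8-hydroxy-5-methyl-7-oxo-2,3,4,7-tetrahydrocyclohepta[b]pyran-2-yl]buta-1,3-dien-1-yl]-3,5-dimethyl-3,4-dihydrocyclohepta[b]pyran-7(2H)-one (CNP0332980.1)
Conditions: LiOH, THF/H2O, rt; then dilute HCl to pH 5, 0 °C
Reagents that add atoms: lithium hydroxide, [Li+].[OH-]
Why: A 2-methoxytropone is a vinylogous ester, so hydroxide adds ipso at C7 (the position α to the tropone carbonyl, the usual site of nucleophilic attack) and methoxide leaves, giving the tropolonate and after mild acidification the tropolone, whose rapidly exchanging tautomers are the target as drawn.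

**Compound list**

1 | dimethyl (4R,5R)-2,2-dimethyl-1,3-dioxolane-4,5-dicarboxylate | COC(=O)[C@@H]1OC(C)(C)O[C@H]1C(=O)OC | starting material
2 | (4R,5R)-2,2-dimethyl-1,3-dioxolane-4,5-dicarbaldehyde | O=C[C@@H]1OC(C)(C)O[C@H]1C=O | intermediate
3 | (4S,5S)-4,5-diethynyl-2,2-dimethyl-1,3-dioxolane | C#C[C@@H]1OC(C)(C)O[C@H]1C#C | intermediate
4 | (3S,4S)-hexa-1,5-diyne-3,4-diol | C#C[C@H](O)[C@@H](O)C#C | intermediate
5 | (4S,5S)-2-ethoxy-2-ethyl-4,5-diethynyl-1,3-dioxolane | CCC1(OCC)O[C@@H](C#C)[C@H](C#C)O1 | intermediate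
6 | (3S,4S)-4-hydroxyhexa-1,5-diyn-3-yl propanoate | CCC(=O)O[C@@H](C#C)[C@@H](O)C#C | intermediate
7 | (3S,4S)-hexa-1,5-diyne-3,4-diyl acetate propanoate | CCC(=O)O[C@@H](C#C)[C@@H](OC(C)=O)C#C | intermediate
8 | (1E,3S,4S,5E)-1,6-bis(4,4,5,5-tetramethyl-1,3,2-dioxaborolan-2-yl)hexa-1,5-diene-3,4-diyl acetate propanoate | CCC(=O)O[C@@H](/C=C/B1OC(C)(C)C(C)(C)O1)[C@@H](OC(C)=O)/C=C/B1OC(C)(C)C(C)(C)O1 | intermediate
9 | (4-methoxyphenyl)methanol | COc1ccc(CO)cc1 | starting material
10 | (1E,3S,4S,5E)-1,6-bis[(4-methoxybenzyl)oxy]hexa-1,5-diene-3,4-diyl acetate propanoate | CCC(=O)O[C@@H](/C=C/OCc1ccc(OC)cc1)[C@@H](OC(C)=O)/C=C/OCc1ccc(OC)cc1 | intermediate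
11 | bis(trimethylsilyl ketene acetal) of 10 (propanoate-derived unit E, methyl cis to the allylic oxygen) | C/C=C(/O[Si](C)(C)C)O[C@@H](/C=C/OCc1ccc(OC)cc1)[C@@H](OC(=C)O[Si](C)(C)C)/C=C/OCc1ccc(OC)cc1 | intermediate
12 | bis(trimethylsilyl) (2S,3S,4E,6E,8R)-3,8-bis[(4-methoxybenzyl)oxy]-2-methyldeca-4,6-dienedioate | C[Si](C)(C)OC(=O)[C@@H](C)[C@@H](OCc1ccc(OC)cc1)/C=C/C=C/[C@H](OCc1ccc(OC)cc1)CC(=O)O[Si](C)(C)C | intermediate
13 | (2S,3S,4E,6E,8R)-3,8-bis[(4-methoxybenzyl)oxy]-2-methyldeca-4,6-dienedioic acid | OC(=O)[C@@H](C)[C@@H](OCc1ccc(OC)cc1)/C=C/C=C/[C@H](OCc1ccc(OC)cc1)CC(=O)O | intermediate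
14 | (2R,3S,4E,6E,8R)-3,8-bis[(4-methoxybenzyl)oxy]-2-methyldeca-4,6-diene-1,10-diol | OC[C@@H](C)[C@@H](OCc1ccc(OC)cc1)/C=C/C=C/[C@H](OCc1ccc(OC)cc1)CCO | intermediate
15 | (2S,3S,4E,6E,8R)-1,10-diiodo-3,8-bis[(4-methoxybenzyl)oxy]-2-methyldeca-4,6-diene | IC[C@@H](C)[C@@H](OCc1ccc(OC)cc1)/C=C/C=C/[C@H](OCc1ccc(OC)cc1)CCI | intermediate
16 | 2-methylanisole | COc1ccccc1C | starting material
17 | 1-methoxy-2-methylcyclohexa-1,4-diene | COC1=C(C)CC=CC1 | intermediate
18 | rac-7,7-dibromo-1-methoxy-6-methylbicyclo[4.1.0]hept-3-ene (cis-fused, racemic) | COC12CC=CCC1(C)C2(Br)Br | intermediate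
19 | rac-7,7-dibromo-1-methoxy-6-methylbicyclo[4.1.0]heptane-3,4-diol (cis-diol, racemic) | COC12CC(O)C(O)CC1(C)C2(Br)Br | intermediate
20 | rac-7,7-dibromo-1-methoxy-6-methylbicyclo[4.1.0]heptane-3,4-dione | COC12CC(=O)C(=O)CC1(C)C2(Br)Br | intermediate
21 | 5-bromo-2-hydroxy-4-methoxy-6-methylcyclohepta-2,4,6-trien-1-one | COc1cc(O)c(=O)cc(C)c1Br | intermediate
22 | 5-bromo-2,6-dimethoxy-4-methylcyclohepta-2,4,6-trien-1-one | COc1cc(C)c(Br)c(OC)cc1=O | intermediate
23 | bis(alkylzinc iodide) from 15 (C1 and C10 zincated) | I[Zn]C[C@@H](C)[C@@H](OCc1ccc(OC)cc1)/C=C/C=C/[C@H](OCc1ccc(OC)cc1)CC[Zn]I | intermediate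
24 | 5,5'-[(2R,3R,4E,6E,8R)-3,8-bis[(4-methoxybenzyl)oxy]-2-methyldeca-4,6-diene-1,10-diyl]bis(2,6-dimethoxy-4-methylcyclohepta-2,4,6-trien-1-one) | COc1cc(C)c(C[C@@H](C)[C@@H](OCc2ccc(OC)cc2)/C=C/C=C/[C@H](OCc2ccc(OC)cc2)CCc2c(C)cc(OC)c(=O)cc2OC)c(OC)cc1=O | intermediate
25 | 5,5'-[(2R,3R,4E,6E,8R)-3,8-dihydroxy-2-methyldeca-4,6-diene-1,10-diyl]bis(2,6-dimethoxy-4-methylcyclohepta-2,4,6-trien-1-one) | COc1cc(C)c(C[C@@H](C)[C@@H](O)/C=C/C=C/[C@H](O)CCc2c(C)cc(OC)c(=O)cc2OC)c(OC)cc1=O | intermediate
26 | (2R,3R)-7-methoxy-2-[(1E,3E)-4-[(2R)-7-methoxy-5-methyl-8-oxo-2,3,4,8-tetrahydrocyclohepta[b]pyran-2-yl]buta-1,3-dien-1-yl]-3,5-dimethyl-3,4-dihydrocyclohepta[b]pyran-8(2H)-one | Cc1cc(OC)c(=O)cc2c1C[C@@H](C)[C@H](/C=C/C=C/[C@H]1CCc3c(C)cc(OC)c(=O)cc3O1)O2 | intermediate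
27 | (2R,3R)-8-hydroxy-2-[(1E,3E)-4-[(2R)-8-hydroxy-5-methyl-7-oxo-2,3,4,7-tetrahydrocyclohepta[b]pyran-2-yl]buta-1,3-dien-1-yl]-3,5-dimethyl-3,4-dihydrocyclohepta[b]pyran-7(2H)-one (CNP0332980.1) | Cc1cc(=O)c(O)cc2c1C[C@@H](C)[C@H](/C=C/C=C/[C@H]1CCc3c(C)cc(=O)c(O)cc3O1)O2 | target

**Step count and risks**

Total step count: 18. Longest linear sequence: 13 steps (steps 1–9 and 15–18); the tropone branch (steps 10–14) is five steps and joins at step 15.

Steps most likely to fail:

Step 7. The double enolisation may be incomplete, or the acetate enolate may be silylated on carbon. The ketene acetal geometry may erode, which would lower the C2/C3 anti selectivity. The γ-acyloxy enol ether units may ionise under the basic conditions, and the second shift may run through the newly formed alkene instead of its own enol ether. The fallback runs the two [3,3] shifts one after the other without base, as amide acetal (Eschenmoser–Claisen) rearrangements. It sets out from 10. Methanolysis (K2CO3, MeOH, 0 °C) would give (1E,3S,4S,5E)-1,6-bis[(4-methoxybenzyl)oxy]hexa-1,5-diene-3,4-diol F1. One equivalent of 1,1-dimethoxy-N,N-dimethylpropan-1-amine in toluene at 110 °C would then give (2S,3S,4E,6R,7E)-6-hydroxy-3,8-bis[(4-methoxybenzyl)oxy]-N,N,2-trimethylocta-4,7-dienamide F2; the ketene N,O-acetal has its methyl cis to the allylic oxygen and uses the same chair, and unreacted diol is recycled. 1,1-Dimethoxy-N,N-dimethylethan-1-amine under the same conditions would rearrange the remaining carbinol to (2S,3S,4E,6E,8R)-3,8-bis[(4-methoxybenzyl)oxy]-N1,N1,N10,N10,2-pentamethyldeca-4,6-dienediamide F3. LiNH2BH3 (THF, 0 °C → rt) would reduce both tertiary amides to primary alcohols, and the route is rejoined at 14.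

Step 15. Oxidative addition or transmetallation at the di-ortho-substituted bromotropone may be slow, so that protodezincation, β-hydride elimination or attack of the organozinc on the methoxytropone takes over, and the second coupling may stall after the first. The fallback changes the organometallic partner to boron (B-alkyl Suzuki–Miyaura coupling). It sets out from 15. Iodine–lithium exchange (tBuLi, Et2O, −78 °C) and capture with 9-methoxy-9-borabicyclo[3.3.1]nonane would give dilithium [(2R,3R,4E,6E,8R)-3,8-bis[(4-methoxybenzyl)oxy]-2-methyldeca-4,6-diene-1,10-diyl]bis(9-methoxy-9-boranuidabicyclo[3.3.1]nonane) F4. This is coupled without isolation with two equivalents of 22 (PdCl2(dppf), aq. K3PO4, DMF, rt), and the route is rejoined at 24.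

Step 18. Hydroxide may add at C9a and C9a' instead of C7 and C7', which would open the dihydropyran rings irreversibly. The fallback cleaves the O–CH3 bond instead of the ring C–O bond: MgI2 in Et2O/toluene at rt to 40 °C chelates the tropone carbonyl and the neighbouring methoxy oxygen, and iodide removes the methyl group by SN2. It sets out from 26 and comes back at 27 after work-up at pH 5, with no new compound on the way.

Further compounds
F1 | step 7 | (1E,3S,4S,5E)-1,6-bis[(4-methoxybenzyl)oxy]hexa-1,5-diene-3,4-diol | O[C@@H](/C=C/OCc1ccc(OC)cc1)[C@@H](O)/C=C/OCc1ccc(OC)cc1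
F2 | step 7 | (2S,3S,4E,6R,7E)-6-hydroxy-3,8-bis[(4-methoxybenzyl)oxy]-N,N,2-trimethylocta-4,7-dienamide | CN(C)C(=O)[C@@H](C)[C@@H](OCc1ccc(OC)cc1)/C=C/[C@@H](O)/C=C/OCc1ccc(OC)cc1
F3 | step 7 | (2S,3S,4E,6E,8R)-3,8-bis[(4-methoxybenzyl)oxy]-N1,N1,N10,N10,2-pentamethyldeca-4,6-dienediamide | CN(C)C(=O)[C@@H](C)[C@@H](OCc1ccc(OC)cc1)/C=C/C=C/[C@H](OCc1ccc(OC)cc1)CC(=O)N(C)C
F4 | step 15 | dilithium [(2R,3R,4E,6E,8R)-3,8-bis[(4-methoxybenzyl)oxy]-2-methyldeca-4,6-diene-1,10-diyl]bis(9-methoxy-9-boranuidabicyclo[3.3.1]nonane) | [Li+].[Li+].CO[B-]1(C[C@@H](C)[C@@H](OCc2ccc(OC)cc2)/C=C/C=C/[C@H](OCc2ccc(OC)cc2)CC[B-]2(OC)C3CCCC2CCC3)C2CCCC1CCC2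
F0 | step 18 | none | none
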